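**Retrosynthetic overview**
1. Target 11 comes from the fully protected flavone 10 by one BCl3 operation that cleaves the 4'-O-benzyl ether and, by chelation to C4=O, only the 5-O-methyl ether.
2. Key step: the γ-pyrone C ring (the only ring built, and built last) is closed in one pot by Pd-catalysed three-component carbonylative annulation of iodophenol 4, CO and aryl alkyne 7. This forms C4a–C4, C4–C3 and O1–C2 and replaces the usual chalcone or Baker–Venkataraman sequence.
3. A ring: 4 comes from 3,4,5-trimethoxyphenol 1, whose two equivalent ortho C–H positions are used in turn (Br then OMe; then I).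
4. B ring: 7 comes from syringaldehyde 5 by O-benzylation and Seyferth–Gilbert homologation.

Assumption: the target has no stereocentre, stereogenic axis or stereogenic double bond, so it is achiral and no stereocontrol is required.

**Route**

Step 1
Reactants: 1 3,4,5-trimethoxyphenol
Product: 2 2-bromo-3,4,5-trimethoxyphenol
Conditions: NBS (1.0 equiv), CH2Cl2, −78 → 0 °C
Reagents that add atoms: N-bromosuccinimide, O=C1CCC(=O)N1Br
Why: Electrophilic aromatic bromination ortho to the free OH; the para position is blocked and the two ortho C–H are equivalent, so one equivalent of NBS at low temperature gives a single monobromide.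

Step 2
Reactants: 2 2-bromo-3,4,5-trimethoxyphenol
Product: 3 2,3,4,5-tetramethoxyphenol
Conditions: NaOMe (6 equiv), CuBr (20 mol%), MeOH/DMF, 110 °C, Ar; aq. HCl work-up
Reagents that add atoms: sodium methoxide, C[O-].[Na+]
Why: Ullmann-type Cu(I)-catalysed methoxylation of an ortho-bromophenoxide, the reaction type that converts 5-bromovanillin to syringaldehyde; the phenoxide is a spectator and is re-protonated on work-up.

Step 3
Reactants: 3 2,3,4,5-tetramethoxyphenol
Product: 4 2-iodo-3,4,5,6-tetramethoxyphenol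
Conditions: I2 (1.05 equiv), NaHCO3, THF/H2O, 0 °C → rt, dark
Reagents that add atoms: iodine, II
Why: Electrophilic aromatic iodination at the only remaining ring C–H, which is ortho to the phenol; the mild I2/bicarbonate system limits oxidation of the electron-rich ring to a quinone.

Step 4
Reactants: 5 syringaldehyde (4-hydroxy-3,5-dimethoxybenzaldehyde)
Product: 6 4-(benzyloxy)-3,5-dimethoxybenzaldehyde
Conditions: BnBr, K2CO3, DMF, 60 °C
Reagents that add atoms: benzyl bromide, BrCc1ccccc1
Why: Williamson etherification; the benzyl ether keeps the phenol from deactivating the aldehyde as a phenoxide in step 5 and from trapping the acyl-palladium in step 6, and it is cleaved by the same Lewis acid used in the last step.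

Step 5
Reactants: 6 4-(benzyloxy)-3,5-dimethoxybenzaldehyde
Product: 7 2-(benzyloxy)-5-ethynyl-1,3-dimethoxybenzene
Conditions: dimethyl (1-diazo-2-oxopropyl)phosphonate, K2CO3, MeOH, 0 °C → rt
Reagents that add atoms: dimethyl (1-diazo-2-oxopropyl)phosphonate (Bestmann–Ohira reagent), COP(=O)(OC)C(=[N+]=[N-])C(C)=O
Why: Seyferth–Gilbert homologation in the Ohira–Bestmann variant; dimethyl (diazomethyl)phosphonate formed in situ olefinates the aldehyde and the diazoalkene loses N2 with a 1,2-hydrogen shift to give the terminal alkyne.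

Step 6
Reactants: 4 2-iodo-3,4,5,6-tetramethoxyphenol; 7 2-(benzyloxy)-5-ethynyl-1,3-dimethoxybenzene (1.3 equiv)
Product: 10 4'-benzyloxy-5,6,7,8,3',5'-hexamethoxyflavone, via aryl ynone 8 (not isolated), via diethylamino enone 9 (not isolated)
Conditions: PdCl2(dppf) (5 mol%), CO (10 atm), Et2NH, 120 °C, autoclave
Reagents that add atoms: carbon monoxide, [C-]#[O+]
Why: Pd-catalysed carbonylative Sonogashira annulation: oxidative addition of Ar–I, CO insertion and alkynylation of the acyl-palladium give ynone 8; Et2NH adds to it to give enaminone 9, which closes by 6-endo addition–elimination of the ortho-phenol, so the flavone forms and not the 5-exo aurone.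

Step 7
Reactants: 10 4'-benzyloxy-5,6,7,8,3',5'-hexamethoxyflavone
Product: 11 5,4'-dihydroxy-6,7,8,3',5'-pentamethoxyflavone
Conditions: BCl3 (4 equiv), pentamethylbenzene (3 equiv), CH2Cl2, −78 → 0 °C; then MeOH/H2O
Reagents that add atoms: none
Why: Lewis-acid ether cleavage; BCl3 removes the aryl benzyl ether at low temperature (benzyl cation trapped by pentamethylbenzene) and its chelate with the C4 carbonyl directs demethylation to the peri 5-OMe only, while the other five methoxy groups lack this activation and survive at 0 °C or below.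

**Compound list**
1 | 3,4,5-trimethoxyphenol | COc1cc(O)cc(OC)c1OC | starting material
2 | 2-bromo-3,4,5-trimethoxyphenol | COc1cc(O)c(Br)c(OC)c1OC | intermediate
3 | 2,3,4,5-tetramethoxyphenol | COc1cc(O)c(OC)c(OC)c1OC | intermediate
4 | 2-iodo-3,4,5,6-tetramethoxyphenol | COc1c(O)c(I)c(OC)c(OC)c1OC | intermediate
5 | syringaldehyde (4-hydroxy-3,5-dimethoxybenzaldehyde) | COc1cc(C=O)cc(OC)c1O | starting material
6 | 4-(benzyloxy)-3,5-dimethoxybenzaldehyde | COc1cc(C=O)cc(OC)c1OCc1ccccc1 | intermediate
7 | 2-(benzyloxy)-5-ethynyl-1,3-dimethoxybenzene | COc1cc(C#C)cc(OC)c1OCc1ccccc1 | intermediate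
8 | 3-[4-(benzyloxy)-3,5-dimethoxyphenyl]-1-(2-hydroxy-3,4,5,6-tetramethoxyphenyl)prop-2-yn-1-one | COc1cc(C#CC(=O)c2c(O)c(OC)c(OC)c(OC)c2OC)cc(OC)c1OCc1ccccc1 | intermediate (not isolated)
9 | (E)-3-[4-(benzyloxy)-3,5-dimethoxyphenyl]-3-(diethylamino)-1-(2-hydroxy-3,4,5,6-tetramethoxyphenyl)prop-2-en-1-one | CCN(CC)/C(=C/C(=O)c1c(O)c(OC)c(OC)c(OC)c1OC)c1cc(OC)c(OCc2ccccc2)c(OC)c1 | intermediate (not isolated)
10 | 4'-benzyloxy-5,6,7,8,3',5'-hexamethoxyflavone (2-[4-(benzyloxy)-3,5-dimethoxyphenyl]-5,6,7,8-tetramethoxy-4H-chromen-4-one) | COc1cc(-c2cc(=O)c3c(OC)c(OC)c(OC)c(OC)c3o2)cc(OC)c1OCc1ccccc1 | intermediate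
11 | 5,4'-dihydroxy-6,7,8,3',5'-pentamethoxyflavone | COc1cc(-c2cc(=O)c3c(O)c(OC)c(OC)c(OC)c3o2)cc(OC)c1O | target

**Step count**
Total: 7 steps. Longest linear sequence: 5 steps (1 → 2 → 3 → 4 → 10 → 11); the B-ring branch (5 → 6 → 7) joins at step 6.

**Three steps most likely to fail, with fallbacks**

First, step 6. The aryl iodide is flanked by OH and OMe and is very electron-rich, so oxidative addition is slow. Aminocarbonylation to the N,N-diethylamide or CO-free Sonogashira coupling followed by benzofuran formation could compete. The fallback abandons the carbonylative disconnection and sets out from phenol 3 and aldehyde 6. Fries-type C-acetylation of 3 at its only free position (AcOH, BF3·OEt2, 90 °C) gives 1-(2-hydroxy-3,4,5,6-tetramethoxyphenyl)ethan-1-one F1. Claisen–Schmidt condensation of F1 with 6 (KOH, EtOH, rt) gives the chalcone (E)-3-[4-(benzyloxy)-3,5-dimethoxyphenyl]-1-(2-hydroxy-3,4,5,6-tetramethoxyphenyl)prop-2-en-1-one F2. Oxidative cyclisation of F2 (cat. I2, DMSO, 120 °C) comes back to the route at 10.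

Second, step 2. The bromide is hindered and electron-rich, so hydrodebromination back to 1 and air oxidation of the product can erode the yield. The fallback replaces the copper C–O coupling by a metalation–oxidation sequence and sets out from 2. O-Benzylation (BnBr, K2CO3, DMF) gives 1-(benzyloxy)-2-bromo-3,4,5-trimethoxybenzene F3. Bromine–lithium exchange (n-BuLi, THF, −78 °C), borylation with B(OMe)3 and oxidation with H2O2/NaOH give 6-(benzyloxy)-2,3,4-trimethoxyphenol F4. O-Methylation (MeI, K2CO3, acetone) gives 1-(benzyloxy)-2,3,4,5-tetramethoxybenzene F5. Hydrogenolysis (H2, Pd/C, EtOAc) comes back to the route at 3.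

Third, step 7. Both cleavages must go to completion without loss of the 6-OMe (next to the new 5-O–boron chelate) or a 3'/5'-OMe (next to the freed 4'-oxygen). The fallback separates the two deprotections by mechanism and sets out from 10. Hydrogenolysis of the benzyl ether (H2, 1 atm, Pd/C, EtOAc/MeOH, rt) gives 2-(4-hydroxy-3,5-dimethoxyphenyl)-5,6,7,8-tetramethoxy-4H-chromen-4-one F6. Chelation-controlled mono-demethylation of the 5-OMe (AlCl3, MeCN, 60 °C; then aq. HCl) comes back to the route at 11.

**Further compounds**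
F1 | step 6 | 1-(2-hydroxy-3,4,5,6-tetramethoxyphenyl)ethan-1-one | CC(=O)c1c(O)c(OC)c(OC)c(OC)c1OC
F2 | step 6 | (E)-3-[4-(benzyloxy)-3,5-dimethoxyphenyl]-1-(2-hydroxy-3,4,5,6-tetramethoxyphenyl)prop-2-en-1-one | COc1cc(/C=C/C(=O)c2c(O)c(OC)c(OC)c(OC)c2OC)cc(OC)c1OCc1ccccc1
F3 | step 2 | 1-(benzyloxy)-2-bromo-3,4,5-trimethoxybenzene | COc1cc(OCc2ccccc2)c(Br)c(OC)c1OC
F4 | step 2 | 6-(benzyloxy)-2,3,4-trimethoxyphenol | COc1cc(OCc2ccccc2)c(O)c(OC)c1OC
F5 | step 2 | 1-(benzyloxy)-2,3,4,5-tetramethoxybenzene | COc1cc(OCc2ccccc2)c(OC)c(OC)c1OC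
F6 | step 7 | 2-(4-hydroxy-3,5-dimethoxyphenyl)-5,6,7,8-tetramethoxy-4H-chromen-4-one | COc1cc(-c2cc(=O)c3c(OC)c(OC)c(OC)c(OC)c3o2)cc(OC)c1O
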